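- Sunday's: solid substrate 0.0020 M; the very flask that is asked about, followed so far
- flask: solid substrate 0.0020 M; time 5.0 min
Sunday's run (percent of the solid substrate charged)

| time / s | starting material / % | target / % | isomer of the product / % | solid substrate / % |
|---|---|---|---|---|
| 25.0 | 10.2 | 3.1 | 3.3 | 84.5 |
| 50.0 | 17.7 | 6.5 | 4.6 | 71.6 |
| 80.0 | 20.8 | 12.7 | 6.8 | 56.1 |
| 90.0 | 21.5 | 14.4 | 8.2 | 53.8 |
| 120 | 23.6 | 21.2 | 7.5 | 41.9 |

(readings scatter by 1 percentage point)
- at the start none of the solid substrate is in solution
- a reading or a percentage of target counts all its forms, free or not
- starting material means what is dissolved; the solid is not counted in it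
- the species in which most of what was charged as solid substrate, at 5.0 min sits (starting material / target / isomer of the product)
- the largest share itself, whichever of these holds it, in percent of the solid substrate charged

- Late in Sunday's flask, at 120 s, starting material still read above target (23.6% against 21.2%), so I turned the question round: for a rival to hold as much as target at 5.0 min, target had to end at or below 50%.
- From the readings at 50.0 s and 120 s I took 0.610 min⁻¹ as the target clock, the fraction of dissolved starting material turned into target per minute, an apparent first-order constant.
- By that clock taken alone, the fraction left at 5.0 min of the portion of starting material standing at 120 s came to 16.0%, but solid substrate still read 41.9% at 120 s, so I reckoned with the level of starting material instead: stopping target at 50% needed a mean starting material of 15.7% over that stretch, less than its last reading; holding that reading, I reckoned 64.4% target.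
- The forecast said target, at 62% (53% to 71%), a little below my figure, and held of one rival that “The isomer has plateaued near 8%, so it stays minor”.
- The flask gave target at 66.0%, of which 36.8% stood as crystals. From 50.9% target at 3.75 min, with starting material going from 26.8% to 13.7%, the clock gives 66.3% at 5.0 min.

    solid substrate ⇌ starting material, rate k1*(cs1 - [starting material]) while solid is left; crystals form when [starting material] > cs1 (solubility = 1.10 mM, k = 0.0130 s⁻¹)
    starting material ⇌ isomer of the product (K = 0.330, k = 0.0250 s⁻¹)
    2 starting material → self-condensation product (k = 2.70 M⁻¹ s⁻¹)
    starting material ⇌ target (K = 24.0, k = 0.0110 s⁻¹)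
    crystals ⇌ target, rate k5*(cs5 - [target]) while solid is left; crystals form when [target] > cs5 (solubility = 0.580 mM, k = 0.980 s⁻¹)

- In the neighbour read at 2.0 min, the clock, starting from 11.1% target at 1.25 min with starting material going from 21.2% to 24.6%, gives 21.6%; the computed target there is 22.2%.

The data were generated by integration for an exercise; the scatter is artificial.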